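## Structural features

The target is a cis-fused bicycle in which a 1,2-dioxane (O1, O2, C3, C4, C5, C6) shares its C3–C4 bond with a γ-butyrolactone (C1 carbonyl, C2 methylene, C3, C4 and the ring oxygen on C4). C6 is a fully substituted peroxy carbon carrying a methyl group and an unbranched hexadecyl chain (C7 onwards). C4 is a fully substituted carbinol carbon with a methyl group, and C3 is the only stereogenic methine. C3 and C4 are neighbours, whereas C6 is separated from C4 by the C5 methylene, which offers no handle. In the (3S,4S,6R) isomer the lactone oxygen, C2 and C7 lie on one face of the dioxane and the two methyl groups on the other. The O–O bond is the fragile element: it rules out catalytic hydrogenation, dissolving or low-valent metals, warm phosphines and strong hydride donors. The C3 hydrogen sits on a peroxy carbon and is β to the lactone carbonyl, so the target and most precursors are base-sensitive (Kornblum–DeLaMare cleavage, β-elimination). The real difficulty is to place a peroxide between a secondary and a quaternary carbon with absolute control at C6, far from any directing group. The key step exploits that C3, C4, C5 and C6 with their two methyl groups form the carbon pattern of a 1,3-dimethylcyclohexa-1,3-diene. When C2 and C7 are tied together as the carbinol carbons of a cis-dihydrodiol, the dioxane becomes the O–O bridge of a 2,3-dioxabicyclo[2.2.2]octene, and the cis relation of the side arms at C3 and C6 follows from the bicycle.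

## Logic of the disconnections

20 back to 19. The C5–H bond of 20 is replaced by C5–I. The lactone oxygen can only be brought to C4 together with an electrophile at C5, and iodine can be removed later without a reductant that breaks O–O. The skeleton is unchanged, but 19 is the direct product of a ring closure. The forward step must deliver a hydrogen atom to the C5 radical faster than that radical attacks the neighbouring peroxide.

19 back to 18. The C7–C8 single bond is traced to a C7=C8 double bond. The alkene is the mark of a carbonyl olefination, the mildest way to attach fifteen carbons next to the quaternary C6. A site for C–C bond formation appears. The forward step must add H2 to C=C while leaving O–O, C–I and the lactone alone.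

18 back to 17. The C4–O bond of the lactone and the C5–I bond are cut, which opens the lactone and returns C4 and C5 to an alkene. One ring and two stereocentres disappear, and C4 need not be made as a separate quaternary carbinol. The carboxyl must add to C4 and not C5, on the face of its own tether, and the iodine electrophile must spare the C7=C8 alkene.

17 back to 15. C1 is taken from the acid to the enol-ether level (through 16): the C1=O bonds are exchanged for a C1=C2 bond bearing OMe. The enol ether is what a one-carbon olefination leaves, and it tolerates ylides. The forward step must protonate C2 faster than acid ionises the allylic C3–O bond, and oxidise the aldehyde before it eliminates the peroxide.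

15 back to 10 and 14. The C7=C8 bond is cut; 14 comes from 13, and 13 from 11 and 12 by one P–C bond. Fifteen carbons leave in one cut and come from a bought bromide. The ylide must add to a formyl group on a quaternary carbon faster than it removes the C3 hydrogen.

10 back to 7 and 9 (9 from 8). The C1=C2 bond is cut. Both side arms now end in formyl groups, so the two arms become the two halves of one functional group pair. The ylide must tell the formyl group on the C3 methine from the one on the quaternary C6.

7 back to 6. The formyl carbons C2 and C7 are joined by a C2–C7 bond as a cis-diol. The cis relation of the arms is then guaranteed by a ring and need not be controlled. The price is a glycol cleavage under neutral conditions, because C3–H becomes α to a formyl group.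

6 back to 5. The two O–H bonds are exchanged for the C–O bonds of an isopropylidene acetal, the group that blocks one face in the preceding step. The forward hydrolysis must leave the peroxide bridge intact.

5 back to 4 and dioxygen. The C3–O and C6–O bonds are cut together in a retro-(4+2) step. The peroxide, one ring and two stereocentres vanish, leaving a diene whose only stereocentres are the two carbinol carbons. Oxygen must add to the diene termini on the face opposite the acetal and must not abstract allylic hydrogen.

4 back to 2 and 3. The two acetal C–O bonds are cut. This is a protecting-group operation; the forward step must be mild enough that 2 does not dehydrate to a phenol.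

2 back to 1. The C–O bonds at C2 and C7 are cut, which restores the aromatic ring and removes all stereochemistry. The forward step must dihydroxylate one of the two equivalent unsubstituted 4,5-bonds of 1 on one face only, which is the task of a dioxygenase.

## Other disconnections considered

Alternative 1: The cut is the C6–O1 bond alone.
- Forward key step: PdCl2(MeCN)2 would bind the alkene and the C8 hydroxyl of the open-chain hydroperoxyacetal A1. A1 is an (E)-C6=C7 allylic alcohol whose C3 carries OMe and OOH and whose C4 carbinol is a triethylsilyl ether. The terminal peroxy oxygen would add to C6 in a 6-exo mode while the C8 hydroxyl leaves, giving the 3-methoxy-1,2-dioxane A2 with an (E)-C7=C8 alkene. For a syn SN2′ course the (8R) alcohol is the matching substrate.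
- In its favour: the quaternary C6 centre would be set from a secondary carbinol that routine asymmetric reduction can supply. The chain is present from the start, the catalyst is neutral, and no two like groups need to be told apart later.
- Against it here: A1 needs three separately made stereo-elements (C4, C8, alkene geometry). A hydroperoxyacetal usually comes from ozonolysis in methanol, which would have to spare the electron-rich C6=C7 alkene. Divalent palladium could dehydrate the hydroperoxyacetal to an ester or oxidise the allylic alcohol. A2 still lacks C1 and C2, so a peroxycarbenium substitution at C3 (with its own cis/trans question), desilylation, lactonisation and diimide reduction must follow.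
- Comparison: structurally it closes the dioxane by one C–O bond where the chosen plan forms both at once. Mechanistically it relies on an ordered transition state at a trisubstituted alkene, where the chosen plan relies on a suprafacial cycloaddition that cannot give the trans isomer. In step count it should be longer overall. It is better in that no ylide meets a base-sensitive dioxine, no two formyl groups need to be told apart, and it does not rest on an assumed enzyme selectivity. It is equal in the diimide finish.

Alternative 2: The cuts are C5–C6 and the lactone C4–O bond.
- Forward key step: Me3SiOTf would ionise the ketal carbon C6 of the acyclic alkynyl peroxyketal A3. In A3 the peroxide links C3 to a C6 that carries methyl, methoxy and hexadecynyl groups; C3 carries an isopropenyl group and a tert-butyl acetate arm. The terminal alkene carbon C5 would attack the peroxycarbenium ion (6-endo), and the ester carbonyl would capture the tertiary C4 cation with loss of isobutene, giving the C6-alkynyl bicyclic lactone A4.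
- In its favour: it forms a C–C bond and both rings in one step from a precursor with a single fixed stereocentre. Only reduction of the alkyne with diimide would remain.
- Against it here: C6 would be set in a cationic chair in which only the small size difference between methyl and alkynyl decides the face. Peroxycarbenium ions can fragment by Hock- or Criegee-type shifts. The secondary allylic peroxide of A3 is itself hard to obtain as one enantiomer, since displacement by a peroxide nucleophile at an allylic carbon can scramble. The alkyne needs two diimide additions.
- Comparison: on structure and step economy it is the better plan. It is more convergent, the post-key-step work is one step against nine, and no iodine or tin is needed. It is equal in relaying C4 from C3 through ring fusion. The chosen plan is better at the hardest point, the configuration of C6 relative to C3, which the bicycle enforces; the cationic cascade leaves that to a modest conformational bias.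

Alternative 3: The cuts are O2–C3, C2–C1 and the lactone C1–O bond.
- Forward key step: Pd(OAc)2 with benzoquinone under CO would make the C6 hydroperoxide of the open-chain precursor A5 add to the vinyl group on C4 (O–C3, 6-exo). A5 is a tertiary (E)-alkenyl hydroperoxide with a tertiary vinyl carbinol at C4. CO would insert at C2, and the C4 hydroxyl would take the acyl group, giving the bicyclic lactone A6 with an (E)-C7=C8 alkene.
- In its favour: three bonds and both rings form in one catalytic step. The cis ring fusion is forced, and only a diimide reduction follows.
- Against it here: A5 already contains both quaternary stereocentres in an acyclic 1,3-relation. The C6 hydroperoxide would usually be introduced through a cationic or radical intermediate that does not control C6, so diastereomers would have to be separated. A free tertiary hydroperoxide must survive divalent palladium, zerovalent palladium formed in turnover, and CO, all of which can reduce it. CO with a peroxide and an oxidant is also a handling hazard.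
- Comparison: it is better in step economy after the key step and in closing the lactone without iodine or tin. It is equal in the diimide finish and in fixing C3 through ring fusion. The chosen plan is better in absolute control of C6, in never handling a free hydroperoxide, and in deriving all three stereocentres from one enzymatic event.

Key step: step 3

Assumption (chemistry): toluene dioxygenase is taken to oxidise an unsubstituted bond next to one methyl group of m-xylene with the facial sense it shows for toluene, giving the (1S,2R) diol as one enantiomer.

## Route

Step 1
Reactants: 1 m-xylene
Product: 2 (1S,2R)-3,5-dimethylcyclohexa-3,5-diene-1,2-diol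
Conditions: E. coli JM109(pDTG601) whole cells (toluene dioxygenase), air, glucose, phosphate buffer pH 7.2, 1 fed as vapour, 30 °C
Reagents that add atoms: dioxygen, O=O
Why: Enzymatic arene cis-dihydroxylation adds both atoms of O2 to one face of an unsubstituted 4,5-bond of an alkylbenzene; the enzyme pocket sets both carbinol stereocentres and is expected to seat the ortho methyl as it seats the methyl of toluene.

Step 2
Reactants: 2 (1S,2R)-3,5-dimethylcyclohexa-3,5-diene-1,2-diol; 3 2,2-dimethoxypropane
Product: 4 (3aR,7aS)-2,2,4,6-tetramethyl-3a,7a-dihydro-1,3-benzodioxole
Conditions: p-TsOH (cat.), acetone, 0 °C; Et3N quench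
Reagents that add atoms: none
Why: Acid-catalysed transacetalisation of a cis-1,2-diol; it is run cold and quenched with amine because the dienediol dehydrates to dimethylphenols under acid, and no stereocentre is touched.

Step 3
Reactants: 4 (3aR,7aS)-2,2,4,6-tetramethyl-3a,7a-dihydro-1,3-benzodioxole
Product: 5 anti endoperoxide acetonide (1,5-dimethyl-2,3-dioxabicyclo[2.2.2]oct-5-ene-7,8-diol isopropylidene acetal; dioxolane on the face opposite the O–O bridge)
Conditions: O2, tetraphenylporphyrin (cat.), visible light, CH2Cl2, −40 °C
Reagents that add atoms: dioxygen, O=O
Why: Energy transfer from the excited porphyrin gives singlet oxygen, which adds as a 2π partner across C3 and C6 of the ring-locked s-cis diene in a concerted suprafacial (4+2) cycloaddition, the reaction type known from α-terpinene to ascaridole and from acetonides of other arene cis-dihydrodiols. The 3,6-dihydro-1,2-dioxine ring is closed by cycloaddition, both C–O bonds forming in one event, and it appears as the O–O bridge of a 2,3-dioxabicyclo[2.2.2]oct-5-ene. C3 and C6 are the new stereocentres: their relative configuration is fixed because both oxygens must land on one face, and their absolute configuration is relayed from the enzyme-set carbinol carbons, since oxygen should approach opposite the dioxolane, whose inward methyl group and ring oxygens block the syn face. The step needs π-facial selectivity and (4+2) over ene selectivity. The acetonide supplies the first and the cisoid diene geometry the second, and low temperature with a stop at full conversion shields the remaining trisubstituted alkene of 5 from a slower ene reaction. The two carbinol carbons later become C2 and C7, so the cis relation of the two side arms is already built in.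

Step 4
Reactants: 5 anti endoperoxide acetonide
Product: 6 endoperoxide cis-diol (1,5-dimethyl-2,3-dioxabicyclo[2.2.2]oct-5-ene-7,8-diol; both hydroxyls anti to the O–O bridge)
Conditions: TFA–H2O–THF (1:1:4), 0 °C to rt
Reagents that add atoms: none
Why: Acid-catalysed acetal hydrolysis; the dialkyl peroxide is a very weak base and its bridgehead C–O bonds cannot ionise, so the bridge should survive and no stereocentre is involved.

Step 5
Reactants: 6 endoperoxide cis-diol
Product: 7 cis-dialdehyde (4,6-dimethyl-3,6-dihydro-1,2-dioxine-3,6-dicarbaldehyde in target numbering; formyl groups cis)
Conditions: NaIO4 on silica gel, CH2Cl2, 0 °C to rt; filtered and used at once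
Reagents that add atoms: none
Why: Malaprade glycol cleavage through a cyclic periodate ester, which forms easily from a rigid cis-diol; the neutral supported reagent avoids enolisation at C3, whose hydrogen is now α to a formyl group, so C3 and C6 keep their configuration.

Step 6
Reactants: 7 cis-dialdehyde; 8 (methoxymethyl)triphenylphosphonium chloride
Product: 10 enol ether aldehyde (C3 2-methoxyvinyl as E/Z mixture; C6 formyl), via (methoxymethylene)triphenylphosphorane 9 (not isolated)
Conditions: 8 (1.0 equiv), KN(SiMe3)2, THF, −78 °C; ylide added slowly to 7, THF, −78 °C
Reagents that add atoms: none
Why: Wittig olefination with a non-stabilised alkoxy ylide; the formyl group on the C3 methine is less hindered than the one on the quaternary C6, so one equivalent of ylide added to the dialdehyde in the cold should react there first, and addition to C=O is expected to outrun deprotonation at C3.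

Step 7
Reactants: 11 1-bromopentadecane; 12 triphenylphosphine
Product: 13 pentadecyltriphenylphosphonium bromide
Conditions: MeCN, reflux
Reagents that add atoms: none
Why: SN2 quaternisation of a phosphine by a primary alkyl bromide.

Step 8
Reactants: 10 enol ether aldehyde; 13 pentadecyltriphenylphosphonium bromide
Product: 15 Z-alkenyl enol ether (C6 (Z)-hexadec-1-enyl; C3 2-methoxyvinyl), via pentadecylidenetriphenylphosphorane 14 (not isolated)
Conditions: 13 (slight excess over base), NaN(SiMe3)2, THF, 0 °C; then 10, −78 to 0 °C
Reagents that add atoms: none
Why: Wittig olefination of an aldehyde without α-hydrogen by a non-stabilised ylide, giving mainly the Z alkene; the geometry does not matter because the bond is saturated in step 11, base is kept below the salt so that no free amide can remove the C3 hydrogen, and hindered dialkyl peroxides are not attacked by ylides in the cold.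

Step 9
Reactants: 15 Z-alkenyl enol ether
Product: 17 dioxine acetic acid (C3 carboxymethyl; C6 (Z)-hexadec-1-enyl), via β-peroxy aldehyde 16 (not isolated)
Conditions: AcOH–NaOAc buffer (pH 4), THF–H2O, rt; then t-BuOH, 2-methyl-2-butene, NaClO2, 0 °C
Reagents that add atoms: water, O; sodium chlorite, [Na+].[O-]Cl=O
Why: Enol ether hydrolysis is general-acid catalysed (rate-limiting protonation at C2), whereas ionisation of the allylic C3–O bond needs specific acid, so a concentrated weak-acid buffer should favour the aldehyde; Pinnick oxidation in the same flask (HClO2, alkene scavenger for HOCl) then gives the acid without touching the alkenes or O–O.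

Step 10
Reactants: 17 dioxine acetic acid
Product: 18 alkenyl iodolactone (cis-fused γ-lactone; iodine at C5 trans to the lactone oxygen; C6 (Z)-hexadec-1-enyl)
Conditions: I2, NaHCO3, MeCN–H2O, 0 °C, dark
Reagents that add atoms: iodine, [I][I]
Why: Kinetic iodolactonisation: the carboxylate opens the iodonium ion of the C4=C5 alkene at the more substituted C4 (5-exo, Markovnikov) from the face of its own tether, which forces the cis ring fusion and sets C4 (R) from C3 with iodine anti at C5; the C7=C8 alkene has no internal nucleophile, so its iodonium ion should revert.

Step 11
Reactants: 18 alkenyl iodolactone
Product: 19 saturated iodolactone (C6 hexadecyl)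
Conditions: KO2CN=NCO2K, AcOH, MeOH–CH2Cl2, 0 °C to rt
Reagents that add atoms: none
Why: Diimide reduction transfers H2 to the only remaining C=C by a concerted syn addition and does not reduce O–O, C–I or the lactone; the acidic medium avoids enolate formation at C2.

Step 12
Reactants: 19 saturated iodolactone
Product: 20 target, (3S,4S,6R) cis-fused dioxane lactone [(3R,4aS,7aS)-3-hexadecyl-3,4a-dimethyltetrahydrofuro[3,2-c][1,2]dioxin-6-one]
Conditions: Bu3SnH (excess, concentrated), Et3B (cat.), air, toluene, 0 °C
Reagents that add atoms: none
Why: Radical-chain dehalogenation: iodine abstraction by the tin radical is far faster than its attack on a hindered dialkyl peroxide, and the ring-held C5 radical is misaligned for backside attack on O1–O2, so concentrated Bu3SnH should quench it before it closes to an epoxide; C5 becomes a methylene and no stereocentre is at stake.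

## Compound list

```
1 | m-xylene | Cc1cccc(C)c1 | starting material
2 | (1S,2R)-3,5-dimethylcyclohexa-3,5-diene-1,2-diol | CC1=CC(C)=C[C@H](O)[C@@H]1O | intermediate
3 | 2,2-dimethoxypropane | COC(C)(C)OC | starting material
4 | (3aR,7aS)-2,2,4,6-tetramethyl-3a,7a-dihydro-1,3-benzodioxole | CC1=CC(C)=C[C@@H]2OC(C)(C)O[C@H]12 | intermediate
5 | anti endoperoxide acetonide | CC1=C[C@]2(C)OO[C@H]1[C@@H]1OC(C)(C)O[C@@H]12 | intermediate
6 | endoperoxide cis-diol | CC1=C[C@]2(C)OO[C@H]1[C@H](O)[C@@H]2O | intermediate
7 | cis-4,6-dimethyl-3,6-dihydro-1,2-dioxine-3,6-dicarbaldehyde (target numbering) | O=C[C@]1(C)C=C(C)[C@H](C=O)OO1 | intermediate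
8 | (methoxymethyl)triphenylphosphonium chloride | [Cl-].COC[P+](c1ccccc1)(c1ccccc1)c1ccccc1 | starting material
9 | (methoxymethylene)triphenylphosphorane (formed in the flask) | COC=P(c1ccccc1)(c1ccccc1)c1ccccc1 | intermediate
10 | enol ether aldehyde (C3 2-methoxyvinyl, E/Z; C6 formyl) | O=C[C@]1(C)C=C(C)[C@H](C=COC)OO1 | intermediate
11 | 1-bromopentadecane | CCCCCCCCCCCCCCCBr | starting material
12 | triphenylphosphine | c1ccc(cc1)P(c1ccccc1)c1ccccc1 | starting material
13 | pentadecyltriphenylphosphonium bromide | [Br-].CCCCCCCCCCCCCCC[P+](c1ccccc1)(c1ccccc1)c1ccccc1 | intermediate
14 | pentadecylidenetriphenylphosphorane (formed in the flask) | CCCCCCCCCCCCCCC=P(c1ccccc1)(c1ccccc1)c1ccccc1 | intermediate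
15 | Z-alkenyl enol ether | C(/CCCCCCCCCCCCCC)=C/[C@]1(C)C=C(C)[C@H](C=COC)OO1 | intermediate
16 | β-peroxy aldehyde (formed in the flask) | C(/CCCCCCCCCCCCCC)=C/[C@]1(C)C=C(C)[C@H](CC=O)OO1 | intermediate
17 | dioxine acetic acid | C(/CCCCCCCCCCCCCC)=C/[C@]1(C)C=C(C)[C@H](CC(=O)O)OO1 | intermediate
18 | alkenyl iodolactone (iodine at C5 trans to lactone oxygen) | C(/CCCCCCCCCCCCCC)=C/[C@]1(C)[C@@H](I)[C@]2(C)OC(=O)C[C@@H]2OO1 | intermediate
19 | saturated iodolactone | CCCCCCCCCCCCCCCC[C@]1(C)[C@@H](I)[C@]2(C)OC(=O)C[C@@H]2OO1 | intermediate
20 | (3S,4S,6R) dioxane-fused lactone, CNP0079571.1 | CCCCCCCCCCCCCCCC[C@]1(C)C[C@]2(C)OC(=O)C[C@@H]2OO1 | target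
```

## Step count and least certain steps

Total steps: 12. Longest linear sequence: 11 steps (steps 1 to 6 and 8 to 12, from 1 to 20); step 7 is a one-step side branch.

**Step 3 (key step).** The most likely failure is loss of chemoselectivity: ene hydroperoxidation at the two allylic methyl groups, or a second oxidation of the product alkene, because the diene is alkyl-rich. Incomplete shielding of the syn face would erode the configuration at C3 and C6. Fallback: from 4 to 5 with ground-state oxygen under radical-cation catalysis, (4-BrC6H4)3N SbCl6 (cat.), O2, CH2Cl2, −78 °C. The aminium salt oxidises the diene to its radical cation, which combines with triplet oxygen and closes to the same endoperoxide through a chain that has no ene channel. This fallback makes no new compound (F0).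

**Step 6.** Site selectivity between the two formyl groups may be incomplete (double olefination, or reaction at C6). The ylide may also act as a base at C3, which starts Kornblum–DeLaMare opening of the O–O bond. Fallback, from 7 back to 15:
- 7 is reduced with NaBH4 in MeOH at −20 °C to the bis(hydroxymethyl)dioxine F1.
- The unhindered C3 hydroxymethyl group is silylated with t-BuPh2SiCl and imidazole to give the mono silyl ether F2; the C6 hydroxymethyl group is neopentylic and should stay free.
- Dess–Martin oxidation gives the C6 aldehyde silyl ether F3, which has no formyl group at C3 and a far less acidic C3 hydrogen.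
- Wittig reaction with 14 gives the Z-alkenyl silyl ether F4.
- HF·pyridine in THF releases the Z-alkenyl alcohol F5, and Dess–Martin oxidation gives the C3 aldehyde F6.
- F6 is olefinated with 9 to give 15.

**Step 9.** Acid may ionise the allylic C3–O bond of the 2-methoxyvinyl dioxine, which is a vinylogous peroxy acetal, or the β-peroxy aldehyde may eliminate the peroxide to a conjugated enal before it is oxidised. Fallback, from 15 to 18: the enol ether is oxidised directly with C5H5NH[CrO3Cl] (pyridinium chlorochromate) buffered with NaOAc in CH2Cl2 to the methyl ester F7, so no free aldehyde forms. F7 is then treated with I2 in MeCN, where the ester carbonyl opens the iodonium ion and iodide removes the methyl group, giving 18.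

**Step 12.** The C5 radical may be captured by the adjacent O–O bond (epoxide formation with ring opening), or the tin radical may attack the peroxide, both of which destroy the dioxane. Fallback, from 17 to 20: the C7=C8 alkene of 17 alone is reduced with diimide (KO2CN=NCO2K, AcOH; the trisubstituted ring alkene reacts much more slowly) to the saturated dioxine acetic acid F8. Catalytic TfOH in CH2Cl2 at 0 °C then protonates C5, and the carboxyl captures the tertiary C4 cation on its own face, giving 20 with no iodine and no radical.

## Further compounds

```
F0 | step 3 | none | none
F1 | step 6 | bis(hydroxymethyl)dioxine | OC[C@]1(C)C=C(C)[C@H](CO)OO1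
F2 | step 6 | mono silyl ether (C3 CH2OSiPh2t-Bu, C6 CH2OH) | OC[C@]1(C)C=C(C)[C@H](CO[Si](c2ccccc2)(c2ccccc2)C(C)(C)C)OO1
F3 | step 6 | C6 aldehyde silyl ether | O=C[C@]1(C)C=C(C)[C@H](CO[Si](c2ccccc2)(c2ccccc2)C(C)(C)C)OO1
F4 | step 6 | Z-alkenyl silyl ether | C(/CCCCCCCCCCCCCC)=C/[C@]1(C)C=C(C)[C@H](CO[Si](c2ccccc2)(c2ccccc2)C(C)(C)C)OO1
F5 | step 6 | Z-alkenyl alcohol | C(/CCCCCCCCCCCCCC)=C/[C@]1(C)C=C(C)[C@H](CO)OO1
F6 | step 6 | C3 aldehyde with Z-alkenyl chain | C(/CCCCCCCCCCCCCC)=C/[C@]1(C)C=C(C)[C@H](C=O)OO1
F7 | step 9 | methyl ester of 17 | C(/CCCCCCCCCCCCCC)=C/[C@]1(C)C=C(C)[C@H](CC(=O)OC)OO1
F8 | step 12 | saturated dioxine acetic acid | CCCCCCCCCCCCCCCC[C@]1(C)C=C(C)[C@H](CC(=O)O)OO1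
A1 | alternative 1 | open-chain (E)-allylic (8R)-alcohol hydroperoxyacetal | CCCCCCCCCCCCCC[C@@H](O)/C=C(/C[C@](C)(O[Si](CC)(CC)CC)[C@H](OC)OO)C
A2 | alternative 1 | 3-methoxy-1,2-dioxane with (E)-hexadec-1-enyl chain at C6 | CCCCCCCCCCCCCC/C=C/[C@]1(C)C[C@](C)(O[Si](CC)(CC)CC)[C@H](OC)OO1
A3 | alternative 2 | acyclic alkynyl peroxyketal tert-butyl ester (either C6 epimer) | CCCCCCCCCCCCCCC#CC(C)(OC)OO[C@@H](CC(=O)OC(C)(C)C)C(C)=C
A4 | alternative 2 | C6-alkynyl dioxane-fused lactone | CCCCCCCCCCCCCCC#C[C@]1(C)C[C@]2(C)OC(=O)C[C@@H]2OO1
A5 | alternative 3 | open-chain C6 hydroperoxide with C4 vinyl carbinol | CCCCCCCCCCCCCC/C=C/[C@@](C)(OO)C[C@](C)(O)C=C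
A6 | alternative 3 | dioxane-fused lactone with (E) C7–C8 alkene | CCCCCCCCCCCCCC/C=C/[C@]1(C)C[C@]2(C)OC(=O)C[C@@H]2OO1
```
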